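**Plan**
- Retrosynthesis: the C5–O(aryl) bond is cut first (inverting Mitsunobu etherification with chromone phenol 6). Then C4a–C5 and O1–C8a are cut in one operation, which opens the carbocycle and the 4-pyranone of the tetrahydrochromone to the acyclic ynedione aldehyde 19. Last, the C4–C4a bond is cut (acetylide + aldehyde).
- Enabling feature: the C4a=C8a bond is shared by the pyranone and the carbocycle, with O1 on C8a and the oxygenated carbon C5 on C4a trans to each other. It is therefore the product of an anti addition of an enol oxygen and a carbonyl carbon across an alkyne C8a≡C4a that already carries the C8–C7–C6 tether.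
- Forward: chromone 6 (3 steps) and aldehyde 11 (3 steps) are made first. D-Arabinose gives alkyne 15, which is joined to 11, desilylated and oxidised three times. The Pd(II) cascade then closes the pyranone and, as the last ring, the carbocycle. Oxidation/reduction at C5, etherification and global deprotection follow.
- Stereochemistry: C6, C7 and C8 are C4, C3 and C2 of D-arabinose and are never touched. C5 is set by hydride delivery anti to the cis-fused dioxolane and is then inverted in the SN2 etherification.

Key step: step 13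

Remark: carbinol centres that are later oxidised (in 8–11, 17, 18) and the anomeric centre of 13 are left open in the SMILES; 21 is drawn without configuration at C5 because both epimers are carried on and converge in step 14.

**Route**

Step 1
Reactants: 1 1-(2-hydroxy-4,5-dimethoxyphenyl)ethan-1-one; 2 ethyl 3-phenylpropanoate
Product: 4 6,7-dimethoxy-2-(2-phenylethyl)-4H-chromen-4-one, via aryl diketone 3 (not isolated)
Conditions: NaH, THF, reflux; then conc. HCl, MeOH, reflux
Reagents that add atoms: none
Why: crossed Claisen condensation of the acetophenone enolate with the ester gives the 1,3-diketone, and acid-catalysed cyclodehydration with the ortho phenol closes the chromone.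

Step 2
Reactants: 4 6,7-dimethoxy-2-(2-phenylethyl)-4H-chromen-4-one
Product: 5 6,7-dihydroxy-2-(2-phenylethyl)-4H-chromen-4-one
Conditions: BBr3, CH2Cl2, −78 °C to rt; H2O
Reagents that add atoms: none
Why: Lewis-acid cleavage of both aryl methyl ethers; the chromone and the phenethyl chain are inert to BBr3.

Step 3
Reactants: 5 6,7-dihydroxy-2-(2-phenylethyl)-4H-chromen-4-one
Product: 6 6-hydroxy-7-(methoxymethoxy)-2-(2-phenylethyl)-4H-chromen-4-one
Conditions: MOMCl (1.0 equiv), K2CO3 (1.1 equiv), acetone, 0 °C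
Reagents that add atoms: chloromethyl methyl ether COCCl
Why: the 7-OH is para to the ring carbon that bears the carbonyl and is the more acidic phenol, so the weak base should deprotonate and alkylate O7 and leave the 6-OH free for step 16.

Step 4
Reactants: 7 3-phenylpropanal
Product: 8 1-phenylhex-5-en-3-ol
Conditions: allylMgBr, Et2O, 0 °C; H2O
Reagents that add atoms: allylmagnesium bromide C=CC[Mg]Br
Why: Grignard 1,2-addition to an unhindered aldehyde; the carbinol centre is left racemic because it becomes the C2 carbonyl carbon in step 12.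

Step 5
Reactants: 8 1-phenylhex-5-en-3-ol
Product: 9 triethyl[(1-phenylhex-5-en-3-yl)oxy]silane
Conditions: TESCl, imidazole, CH2Cl2, 0 °C
Reagents that add atoms: chlorotriethylsilane CC[Si](CC)(CC)Cl
Why: routine silylation of a secondary alcohol; TES is chosen so that it falls together with the primary TBS ether in step 11 while the secondary TBS ether at C8 stays.

Step 6
Reactants: 9 triethyl[(1-phenylhex-5-en-3-yl)oxy]silane
Product: 11 5-phenyl-3-(triethylsilyloxy)pentanal, via secondary ozonide 10 (not isolated)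
Conditions: O3, CH2Cl2, −78 °C; then PPh3, −78 °C to rt
Reagents that add atoms: ozone [O-][O+]=O
Why: ozonolysis of the terminal alkene with reductive work-up gives the β-silyloxy aldehyde; the alkene reacts far faster than the phenyl ring at −78 °C.

Step 7
Reactants: 12 D-arabinose
Product: 13 3,4-O-isopropylidene-D-arabinopyranose
Conditions: Me2C(OMe)2, TsOH·H2O (cat.), DMF, rt
Reagents that add atoms: 2,2-dimethoxypropane COC(C)(C)OC
Why: kinetic transacetalisation engages the cis-3,4-diol of arabinopyranose (a known regioselectivity), which fixes the future C6/C7 cis-diol as a dioxolane and leaves the lactol free.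

Step 8
Reactants: 13 3,4-O-isopropylidene-D-arabinopyranose
Product: 14 1,2-dideoxy-4,5-O-isopropylidene-D-arabino-hex-1-ynitol
Conditions: MeC(O)C(N2)P(O)(OMe)2, K2CO3, MeOH, rt
Reagents that add atoms: dimethyl (1-diazo-2-oxopropyl)phosphonate CC(=O)C(=[N+]=[N-])P(=O)(OC)OC
Why: Ohira–Bestmann homologation of the open-chain aldehyde tautomer of the lactol turns C1 of arabinose into the internal alkyne carbon (future C8a) and adds the future C4a, while the former ring oxygen is released as the primary hydroxyl (future C5).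

Step 9
Reactants: 14 1,2-dideoxy-4,5-O-isopropylidene-D-arabino-hex-1-ynitol
Product: 15 3,6-bis-O-(tert-butyldimethylsilyl)-1,2-dideoxy-4,5-O-isopropylidene-D-arabino-hex-1-ynitol
Conditions: TBSCl (2.5 equiv), imidazole, DMF, rt to 40 °C
Reagents that add atoms: tert-butyldimethylsilyl chloride CC(C)(C)[Si](C)(C)Cl
Why: exhaustive silylation; the primary and the hindered propargylic secondary TBS ether differ enough in lability to be told apart in step 11.

Step 10
Reactants: 15 3,6-bis-O-(tert-butyldimethylsilyl)-1,2-dideoxy-4,5-O-isopropylidene-D-arabino-hex-1-ynitol; 11 5-phenyl-3-(triethylsilyloxy)pentanal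
Product: 17 1-C-[1-hydroxy-5-phenyl-3-(triethylsilyloxy)pentyl]-3,6-bis-O-(tert-butyldimethylsilyl)-1,2-dideoxy-4,5-O-isopropylidene-D-arabino-hex-1-ynitol, via lithium acetylide 16 (not isolated)
Conditions: n-BuLi, THF, −78 °C; then 11, −78 °C; H2O
Reagents that add atoms: none
Why: 1,2-addition of a lithium acetylide to an aldehyde joins the sugar to the C2–C4 fragment; both side-chain carbinol centres are oxidised later, so no control is needed.

Step 11
Reactants: 17 propargylic alcohol (silyl-protected)
Product: 18 3-O-(tert-butyldimethylsilyl)-1,2-dideoxy-1-C-(1,3-dihydroxy-5-phenylpentyl)-4,5-O-isopropylidene-D-arabino-hex-1-ynitol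
Conditions: HF·pyridine, pyridine, THF, 0 °C
Reagents that add atoms: none
Why: buffered HF should cleave the TES ether and the primary TBS ether much faster than the hindered secondary TBS ether at C8, and the isopropylidene acetal is stable to it.

Step 12
Reactants: 18 triol
Product: 19 4-O-(tert-butyldimethylsilyl)-5,6-dideoxy-2,3-O-isopropylidene-6-C-(3-oxo-5-phenylpentanoyl)-aldehydo-D-lyxo-hex-5-ynose
Conditions: Dess–Martin periodinane (4 equiv), CH2Cl2, 0 °C to rt; crude product used at once
Reagents that add atoms: none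
Why: Dess–Martin oxidation should convert the propargylic alcohol into the ynone, the β-hydroxy ketone into the 1,3-diketone and the primary alcohol into the aldehyde without base, so the α-alkoxy aldehyde centre (C6) is not epimerised.

Step 13
Reactants: 19 ynedione aldehyde
Product: 21 (6R,7R,8S)-8-[(tert-butyldimethylsilyl)oxy]-5-hydroxy-6,7-(isopropylidenedioxy)-2-(2-phenylethyl)-5,6,7,8-tetrahydro-4H-chromen-4-one (C5 epimers), via vinylpalladium pyranone 20 (not isolated)
Conditions: Pd(OAc)2 (10 mol %), 2,2'-bipyridine (12 mol %), AcOH, 1,4-dioxane, 60 °C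
Reagents that add atoms: none
Why: Proposed new method: Pd(II) activates the ynone C8a≡C4a of 19, and the enol oxygen of the 1,3-diketone adds to the β-carbon C8a anti to palladium, closing the 4-pyranone (O1–C8a, 6-endo-dig) and leaving the σ-vinylpalladium 20 with Pd on C4a cis to the C8 side chain; the C4a–Pd bond then adds 1,2 to the tethered C5 aldehyde (carbocycle C4a–C5–C6–C7–C8–C8a, exo attack on C=O), and AcOH protonates the palladium alkoxide, so Pd(II) is returned and the step is a redox-neutral isomerisation. The closest known reaction types are the Pd(II)-catalysed Wacker-type 6-endo oxypalladation of β-hydroxy ynones with interception of the vinylpalladium, and the Pd(II)/bipyridine heteropalladation of alkynes that ends in 1,2-addition of the vinylpalladium to a tethered aldehyde; merging them with a diketone enol as the oxygen nucleophile is the new element. The heterocycle should close 6-endo because C8a is the electrophilic β-carbon of the ynone, whereas 5-exo attack would have to occur at the α-carbon C4a. C5 is the only new stereocentre; it forms under substrate control by the dioxolane-fused half-chair, no reliable preference is claimed, and both epimers are carried on because C5 is reset in steps 14 and 15. The step needs carbonyl insertion to outrun protonolysis of 20, which the six-membered tether and the bidentate ligand (keeping a long-lived Pd(II) vinyl) should secure; the cis relationship of Pd and tether is guaranteed by the anti oxypalladation, and the weakly acidic, base-free medium protects the C6 centre α to the aldehyde.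

Step 14
Reactants: 21 C5 alcohol (epimer mixture)
Product: 22 (6S,7R,8S)-8-[(tert-butyldimethylsilyl)oxy]-6,7-(isopropylidenedioxy)-2-(2-phenylethyl)-7,8-dihydro-4H-chromene-4,5(6H)-dione
Conditions: Dess–Martin periodinane, CH2Cl2, rt
Reagents that add atoms: none
Why: oxidation of the secondary C5 alcohol converges both epimers to one ketone; no base is present, so the β-alkoxy ketone should not eliminate.

Step 15
Reactants: 22 C5 ketone
Product: 23 (5R,6R,7R,8S)-8-[(tert-butyldimethylsilyl)oxy]-5-hydroxy-6,7-(isopropylidenedioxy)-2-(2-phenylethyl)-5,6,7,8-tetrahydro-4H-chromen-4-one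
Conditions: NaBH4, CeCl3·7H2O, MeOH, −78 °C
Reagents that add atoms: none
Why: Luche 1,2-reduction of the C5 ketone (the vinylogous-ester C4 carbonyl is far less electrophilic); hydride should add from the α face, anti to the β-oriented cis-fused dioxolane and to the C6–O bond, which sets C5 as R with the hydroxyl cis to O6.

Step 16
Reactants: 23 (5R)-alcohol; 6 6-hydroxy-7-(methoxymethoxy)-2-(2-phenylethyl)-4H-chromen-4-one
Product: 24 (5S,6R,7R,8S)-8-[(tert-butyldimethylsilyl)oxy]-6,7-(isopropylidenedioxy)-5-{[7-(methoxymethoxy)-4-oxo-2-(2-phenylethyl)-4H-chromen-6-yl]oxy}-2-(2-phenylethyl)-5,6,7,8-tetrahydro-4H-chromen-4-one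
Conditions: PPh3, DIAD, toluene–THF, 0 °C to rt
Reagents that add atoms: none
Why: Mitsunobu etherification; the 6-phenoxide (7-OH blocked as MOM ether) should displace the C5 oxyphosphonium by SN2 from the α face, anti to the dioxolane, which inverts C5 to S and gives the 5,6-trans aryl ether.

Step 17
Reactants: 24 protected ether
Product: 25 (5S,6S,7R,8S)-6,7,8-trihydroxy-5-{[7-hydroxy-4-oxo-2-(2-phenylethyl)-4H-chromen-6-yl]oxy}-2-(2-phenylethyl)-5,6,7,8-tetrahydro-4H-chromen-4-one
Conditions: TFA–H2O (9:1), 0 °C to rt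
Reagents that add atoms: none
Why: aqueous acid should remove the isopropylidene acetal, the TBS ether and the aryl MOM ether in one operation; the pyranone and chromone are O-protonated in this medium, which disfavours ionisation of the C5–OAr bond, and no base is present that could trigger elimination and aromatisation.

**Compound list**

1 | 1-(2-hydroxy-4,5-dimethoxyphenyl)ethan-1-one | CC(=O)c1cc(OC)c(OC)cc1O | starting material
2 | ethyl 3-phenylpropanoate | CCOC(=O)CCc1ccccc1 | starting material
3 | 1-(2-hydroxy-4,5-dimethoxyphenyl)-5-phenylpentane-1,3-dione (not isolated) | O=C(CC(=O)CCc1ccccc1)c1cc(OC)c(OC)cc1O | intermediate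
4 | 6,7-dimethoxy-2-(2-phenylethyl)-4H-chromen-4-one | COc1cc2oc(CCc3ccccc3)cc(=O)c2cc1OC | intermediate
5 | 6,7-dihydroxy-2-(2-phenylethyl)-4H-chromen-4-one | Oc1cc2oc(CCc3ccccc3)cc(=O)c2cc1O | intermediate
6 | 6-hydroxy-7-(methoxymethoxy)-2-(2-phenylethyl)-4H-chromen-4-one | COCOc1cc2oc(CCc3ccccc3)cc(=O)c2cc1O | intermediate
7 | 3-phenylpropanal | O=CCCc1ccccc1 | starting material
8 | 1-phenylhex-5-en-3-ol (racemic) | C=CCC(O)CCc1ccccc1 | intermediate
9 | triethyl[(1-phenylhex-5-en-3-yl)oxy]silane (racemic) | C=CCC(O[Si](CC)(CC)CC)CCc1ccccc1 | intermediate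
10 | secondary ozonide of 9, a 3-substituted 1,2,4-trioxolane (not isolated) | C1OC(CC(O[Si](CC)(CC)CC)CCc2ccccc2)OO1 | intermediate
11 | 5-phenyl-3-(triethylsilyloxy)pentanal (racemic) | O=CCC(O[Si](CC)(CC)CC)CCc1ccccc1 | intermediate
12 | D-arabinose (pyranose form) | OC1OC[C@@H](O)[C@@H](O)[C@@H]1O | starting material
13 | 3,4-O-isopropylidene-D-arabinopyranose | OC1OC[C@H]2OC(C)(C)O[C@H]2[C@@H]1O | intermediate
14 | 1,2-dideoxy-4,5-O-isopropylidene-D-arabino-hex-1-ynitol | OC[C@H]1OC(C)(C)O[C@H]1[C@@H](C#C)O | intermediate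
15 | 3,6-bis-O-(tert-butyldimethylsilyl)-1,2-dideoxy-4,5-O-isopropylidene-D-arabino-hex-1-ynitol | CC(C)(C)[Si](C)(C)OC[C@H]1OC(C)(C)O[C@H]1[C@@H](C#C)O[Si](C)(C)C(C)(C)C | intermediate
16 | lithium acetylide of 15 (not isolated) | CC(C)(C)[Si](C)(C)OC[C@H]1OC(C)(C)O[C@H]1[C@@H](C#C[Li])O[Si](C)(C)C(C)(C)C | intermediate
17 | 1-C-[1-hydroxy-5-phenyl-3-(triethylsilyloxy)pentyl]-3,6-bis-O-(tert-butyldimethylsilyl)-1,2-dideoxy-4,5-O-isopropylidene-D-arabino-hex-1-ynitol (mixture at the two side-chain carbinol carbons) | CC(C)(C)[Si](C)(C)OC[C@H]1OC(C)(C)O[C@H]1[C@@H](C#CC(O)CC(O[Si](CC)(CC)CC)CCc2ccccc2)O[Si](C)(C)C(C)(C)C | intermediate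
18 | 3-O-(tert-butyldimethylsilyl)-1,2-dideoxy-1-C-(1,3-dihydroxy-5-phenylpentyl)-4,5-O-isopropylidene-D-arabino-hex-1-ynitol (mixture at the two side-chain carbinol carbons) | OC[C@H]1OC(C)(C)O[C@H]1[C@@H](C#CC(O)CC(O)CCc2ccccc2)O[Si](C)(C)C(C)(C)C | intermediate
19 | 4-O-(tert-butyldimethylsilyl)-5,6-dideoxy-2,3-O-isopropylidene-6-C-(3-oxo-5-phenylpentanoyl)-aldehydo-D-lyxo-hex-5-ynose (ynedione aldehyde) | O=C[C@H]1OC(C)(C)O[C@H]1[C@@H](C#CC(=O)CC(=O)CCc2ccccc2)O[Si](C)(C)C(C)(C)C | intermediate
20 | σ-vinylpalladium(II) acetate of the closed 4-pyranone, Pd on the future C4a, aldehyde still free, bipyridine ligand omitted (not isolated) | O=C[C@H]1OC(C)(C)O[C@H]1[C@@H](c3oc(CCc2ccccc2)cc(=O)c3[Pd]OC(C)=O)O[Si](C)(C)C(C)(C)C | intermediate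
21 | (6R,7R,8S)-8-[(tert-butyldimethylsilyl)oxy]-5-hydroxy-6,7-(isopropylidenedioxy)-2-(2-phenylethyl)-5,6,7,8-tetrahydro-4H-chromen-4-one (5RS) | O=c1cc(CCc2ccccc2)oc2c1C(O)[C@H]3OC(C)(C)O[C@H]3[C@@H]2O[Si](C)(C)C(C)(C)C | intermediate
22 | (6S,7R,8S)-8-[(tert-butyldimethylsilyl)oxy]-6,7-(isopropylidenedioxy)-2-(2-phenylethyl)-7,8-dihydro-4H-chromene-4,5(6H)-dione | O=c1cc(CCc2ccccc2)oc2c1C(=O)[C@H]3OC(C)(C)O[C@H]3[C@@H]2O[Si](C)(C)C(C)(C)C | intermediate
23 | (5R,6R,7R,8S)-8-[(tert-butyldimethylsilyl)oxy]-5-hydroxy-6,7-(isopropylidenedioxy)-2-(2-phenylethyl)-5,6,7,8-tetrahydro-4H-chromen-4-one | O=c1cc(CCc2ccccc2)oc2c1[C@@H](O)[C@H]3OC(C)(C)O[C@H]3[C@@H]2O[Si](C)(C)C(C)(C)C | intermediate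
24 | (5S,6R,7R,8S)-8-[(tert-butyldimethylsilyl)oxy]-6,7-(isopropylidenedioxy)-5-{[7-(methoxymethoxy)-4-oxo-2-(2-phenylethyl)-4H-chromen-6-yl]oxy}-2-(2-phenylethyl)-5,6,7,8-tetrahydro-4H-chromen-4-one | O=c1cc(CCc2ccccc2)oc2c1[C@H](Oc1cc3c(=O)cc(CCc4ccccc4)oc3cc1OCOC)[C@H]5OC(C)(C)O[C@H]5[C@@H]2O[Si](C)(C)C(C)(C)C | intermediate
25 | (5S,6S,7R,8S)-6,7,8-trihydroxy-5-{[7-hydroxy-4-oxo-2-(2-phenylethyl)-4H-chromen-6-yl]oxy}-2-(2-phenylethyl)-5,6,7,8-tetrahydro-4H-chromen-4-one (CNP0248258.1) | O=c1cc(CCc2ccccc2)oc2c1[C@H](Oc1cc3c(=O)cc(CCc4ccccc4)oc3cc1O)[C@@H](O)[C@@H](O)[C@@H]2O | target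

**Count**
Total step count: 17. Longest linear sequence: 11 steps (steps 7–17, from D-arabinose 12).

**Steps most likely to fail**

1. Step 13 (Proposed new method). The vinylpalladium may be protonated before it inserts the aldehyde, or palladium may be bound by the diketonate so that the alkyne is never activated. The fallback makes the C4a–C5 bond by a Nozaki–Hiyama–Kishi cyclisation and uses known reaction types only. It sets out from propargylic alcohol 17. MnO2 oxidises only the propargylic carbinol to the silyl-protected ynone F1. PPTS in MeOH removes the TES group to give the β-hydroxy ynone F2, which cyclises 6-endo-dig under catalytic AgOTf to the 2,3-dihydro-4-pyranone F3. I2/pyridine iodinates the only enone α-carbon (the future C4a) to give the iodo dihydropyranone F4, and IBX dehydrogenates C2–C3 to the 3-iodo-4-pyranone F5, so the halogen is placed without a C3/C4a selectivity problem. HF·pyridine frees the primary alcohol F6, Dess–Martin oxidation gives the iodo aldehyde F7, and CrCl2 with catalytic NiCl2 in DMF closes the carbocycle to 21, where the route is rejoined.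

2. Step 16. The activated C5 oxyphosphonium may eliminate towards C6 (followed by aromatisation of the carbocycle), or the hindered centre may resist SN2 and ionise, eroding inversion. The fallback sets out from alcohol 23, which is converted with Cl3CCN and catalytic DBU into the trichloroacetimidate F8. This alkylates phenol 6 under catalytic TMSOTf at −40 °C, with the phenol entering from the face anti to the dioxolane, and gives 24, where the route is rejoined.

3. Step 12. The 1,3-diketone may be over-oxidised at C3 by excess periodinane, or the ynedione may proto-cyclise to the simple pyranone before the palladium catalyst is added. The fallback carries the C2 carbonyl as a dimethyl ketal so that no free diketone meets the oxidant. Commercial methyl 3-oxo-5-phenylpentanoate F9 is ketalised (HC(OMe)3, MeOH, cat. TsOH) to methyl 3,3-dimethoxy-5-phenylpentanoate F10 and reduced (DIBAL, −78 °C) to 3,3-dimethoxy-5-phenylpentanal F11. The fallback sets out from alkyne 15: its acetylide 16 adds to F11 to give the ketal propargylic alcohol F12. HF·pyridine removes only the primary TBS group to give the ketal diol F13, and Dess–Martin oxidation (two oxidations) gives the ketal ynone aldehyde F14. Brief treatment with aqueous AcOH in THF at rt unmasks the ketone and returns to 19 directly before step 13.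

**Further compounds**

F1 | step 13 | silyl-protected ynone (17 with the propargylic carbinol oxidised) | CC(C)(C)[Si](C)(C)OC[C@H]1OC(C)(C)O[C@H]1[C@@H](C#CC(=O)CC(O[Si](CC)(CC)CC)CCc2ccccc2)O[Si](C)(C)C(C)(C)C
F2 | step 13 | β-hydroxy ynone | CC(C)(C)[Si](C)(C)OC[C@H]1OC(C)(C)O[C@H]1[C@@H](C#CC(=O)CC(O)CCc2ccccc2)O[Si](C)(C)C(C)(C)C
F3 | step 13 | 6-substituted 2-(2-phenylethyl)-2,3-dihydro-4H-pyran-4-one | CC(C)(C)[Si](C)(C)OC[C@H]1OC(C)(C)O[C@H]1[C@@H](C3=CC(=O)CC(CCc2ccccc2)O3)O[Si](C)(C)C(C)(C)C
F4 | step 13 | 5-iodo-2,3-dihydro-4H-pyran-4-one | CC(C)(C)[Si](C)(C)OC[C@H]1OC(C)(C)O[C@H]1[C@@H](C3=C(I)C(=O)CC(CCc2ccccc2)O3)O[Si](C)(C)C(C)(C)C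
F5 | step 13 | 3-iodo-4H-pyran-4-one (iodine on the future C4a) | CC(C)(C)[Si](C)(C)OC[C@H]1OC(C)(C)O[C@H]1[C@@H](c3oc(CCc2ccccc2)cc(=O)c3I)O[Si](C)(C)C(C)(C)C
F6 | step 13 | iodopyranone primary alcohol | OC[C@H]1OC(C)(C)O[C@H]1[C@@H](c3oc(CCc2ccccc2)cc(=O)c3I)O[Si](C)(C)C(C)(C)C
F7 | step 13 | iodopyranone aldehyde | O=C[C@H]1OC(C)(C)O[C@H]1[C@@H](c3oc(CCc2ccccc2)cc(=O)c3I)O[Si](C)(C)C(C)(C)C
F8 | step 16 | C5 trichloroacetimidate of 23 | O=c1cc(CCc2ccccc2)oc2c1[C@@H](OC(=N)C(Cl)(Cl)Cl)[C@H]3OC(C)(C)O[C@H]3[C@@H]2O[Si](C)(C)C(C)(C)C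
F9 | step 12 | methyl 3-oxo-5-phenylpentanoate (purchased) | COC(=O)CC(=O)CCc1ccccc1
F10 | step 12 | methyl 3,3-dimethoxy-5-phenylpentanoate | COC(=O)CC(OC)(OC)CCc1ccccc1
F11 | step 12 | 3,3-dimethoxy-5-phenylpentanal | O=CCC(OC)(OC)CCc1ccccc1
F12 | step 12 | ketal propargylic alcohol | CC(C)(C)[Si](C)(C)OC[C@H]1OC(C)(C)O[C@H]1[C@@H](C#CC(O)CC(OC)(OC)CCc2ccccc2)O[Si](C)(C)C(C)(C)C
F13 | step 12 | ketal diol | OC[C@H]1OC(C)(C)O[C@H]1[C@@H](C#CC(O)CC(OC)(OC)CCc2ccccc2)O[Si](C)(C)C(C)(C)C
F14 | step 12 | ketal ynone aldehyde | O=C[C@H]1OC(C)(C)O[C@H]1[C@@H](C#CC(=O)CC(OC)(OC)CCc2ccccc2)O[Si](C)(C)C(C)(C)C
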